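**One step fails.** In a one-step world X takes J to G, G takes J to L, and the readings balance, but they don't.

| flask | X | J | remark | time |
|---|---|---|---|---|
| west | 0.017 M | 0.0221 M | run made earlier |  |
| north-west | 0.034 M | 0.0221 M | run made earlier |  |
| dawn | 0.017 M | 0.0221 M | everything together at the start | 40 min |
| noon | 0.017 M | 0.0221 M (fed, over 25 min) | all else is in the flask from the start; the feed brings no volume worth counting | 40 min |
| spring | 0.017 M (fed, over 25 min) | 0.0221 M | all else is in the flask from the start; the feed brings no volume worth counting | 40 min |

- west (time / min: G / %, L / %): 4.00: 10.1, 38.5; 8.00: 10.1, 39.5; 12.0: 10.6, 41.2; 15.0: 8.6, 39.4; 20.0: 9.1, 38.8; 25.0: 9.6, 41.7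
- north-west (time / min: G / %, L / %): 0.667: 21.4, 9.6; 1.33: 21.5, 10.0; 2.00: 20.5, 8.6; 2.50: 19.3, 11.1; 3.00: 17.4, 11.2; 4.00: 17.1, 10.3

(readings scatter by 1 percentage point)

1. the flask that comes out highest in share of G in G plus L, or "all alike" when all lie within 1.5 percentage points (dawn / noon / spring / all alike)
2. share of G in G plus L at the end, dawn
3. share of G in G plus L at the end, noon
4. share of G in G plus L at the end, spring

- a reading or a percentage of G counts all its forms, free or not

**Counting turnovers.** West charges 1.30 J per X, yet its mean readings, G 0.0968 and L 0.399 of the charge, account for 0.895 J with L counted double, so 0.406 stays unread. We suppose an unread product takes one J from one X, which makes the read branch 0.549 of the first step. That is a guess, but north-west, with twice the X, gives 0.541, so we keep it. We call the J price the J spent per X turned once G has gone on to L, 1.55.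

**Our estimate.** Dawn should repeat west, with a share near 19.5%. Noon looks the same at first, but G reads 21.4% and later 17.1% in north-west beside unturned X, and noon, with J fed over 25 min, should hold the two together longer than that run lasted, so we put noon below dawn. Spring charges less J per X than the price, which makes J the limiting reagent, and 0.161 of the X should stay unturned. Doesn't that spare G? No, since by this count the J in spring lasts about 21.0 min of the 25 min feed, and the G made in that time should meet J standing above X. So we put spring below dawn too, and name dawn.

The forecast named spring, with 19.8% for dawn, 20% for noon and 28% for spring, on the ground that “J seems to die quickly”.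

**The result.** Dawn gives 17.2%, noon 6.78% and spring 6.04%.

    X + J → G (k = 2.30 M⁻¹ s⁻¹)
    X + J → D (k = 1.60 M⁻¹ s⁻¹)
    J + G → L (k = 4.60 M⁻¹ s⁻¹)
    J + D → L (k = 0.0240 M⁻¹ s⁻¹)
    G ⇌ Z (K = 0.130, k = 0.00550 s⁻¹)
    Q ⇌ G, rate k6*(cs6 - [G]) while solid is left; crystals form when [G] > cs6 (solubility = 3.90 mM, k = 1.10 s⁻¹)
    X + G → E (k = 0.0870 M⁻¹ s⁻¹)

**Price again.** Spring ends with 17% of its X left, against our 16.1%, and J at 0%. The neighbour of dawn with 0.010 M of X charges 2.21 J per X, above the price, so X should be the limiting reagent and 29.9% of the J should remain. That flask ends with X at 0% and J at 23.1% of its own charge, and L stands at 70.1% of the X charged, above the read branch of 54.9%.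

The readings are calculated from invented constants; scatter was added.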